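The target is a C6–C8″ biflavone: unit 1 is the 5,7-dihydroxy-4′-methoxyflavone joined at C6, unit 2 the 5-hydroxy-7,4′-dimethoxyflavone joined at C8. Everything rests on opening ring C (the pyranone) of unit 2 at C4a–C4, C4–C3 and O1–C2. The key step exploits the ortho relationship between C4a and the hindered C8a oxygen flanking the biaryl bond, and the fact that C4 is a carbonyl carbon: one palladium-catalysed operation joins an ortho-iodophenol, carbon monoxide and 4-ethynylanisole and closes that ring. Its precursor is a tetra-ortho-substituted biaryl, a 6-iodo-3,5-dimethoxyphenol bearing at C2 the protected phloroglucinol ring A of unit 1.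

Key step: step 8

Remarks on the chemistry (assumptions):
- The C6–C8″ axis carries four ortho substituents and may be configurationally stable. The target structure defines no axial configuration, so compounds 20 to 24 are taken as racemic about this axis.
- Methoxymethyl ethers protect the C5 and C7 oxygens of unit 1: they direct the metalation that builds the biaryl and tolerate the organolithium steps, where aryl benzyl ethers would risk benzylic lithiation.
- Ring C of unit 1 is closed by a second use of the carbonylative annulation, which avoids a Lewis-acid acetylation next to acid-labile ethers.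

Step 1
Reactants: 1 phloroglucinol (benzene-1,3,5-triol)
Product: 2 3,5-bis(methoxymethoxy)phenol
Conditions: MOMCl (2.0 equiv), i-Pr2NEt, DMF, 0 °C → rt
Reagents that add atoms: chloromethyl methyl ether, COCCl
Why: Base-mediated O-alkylation (Williamson-type acetal ether formation) with two equivalents of chloromethyl methyl ether is a statistical but known protection of phloroglucinol that should give the bis-ether as the main fraction, separable by chromatography from the mono- and tris-ethers.

Step 2
Reactants: 2 3,5-bis(methoxymethoxy)phenol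
Product: 3 1,3-bis(methoxymethoxy)-5-(triisopropylsilyloxy)benzene
Conditions: TIPSCl, imidazole, DMF, rt
Reagents that add atoms: chlorotriisopropylsilane, CC(C)[Si](Cl)(C(C)C)C(C)C
Why: Imidazole-promoted silylation of the one remaining phenol gives a bulky, base-stable and non-directing silyl ether that marks the oxygen destined to become O1 of unit 1.

Step 3
Reactants: 4 3,5-dimethoxyphenol
Product: 5 3,5-dimethoxyphenyl N,N-diethylcarbamate
Conditions: ClCONEt2, K2CO3, MeCN, reflux
Reagents that add atoms: diethylcarbamoyl chloride, CCN(CC)C(Cl)=O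
Why: O-Carbamoylation of the phenol installs the strongest oxygen-based group for directed ortho metalation and at the same time masks the phenol for the cross-coupling.

Step 4
Reactants: 5 3,5-dimethoxyphenyl N,N-diethylcarbamate
Product: 7 2-iodo-3,5-dimethoxyphenyl N,N-diethylcarbamate, via ortho-lithiated carbamate 6 (not isolated)
Conditions: s-BuLi, TMEDA, THF, −78 °C; then I2, −78 °C → rt
Reagents that add atoms: iodine, II
Why: Directed ortho metalation: the carbamate, reinforced by the neighbouring methoxy group, should steer s-BuLi to the carbon between them in preference to the carbon between the two methoxy groups, and iodine traps aryllithium 6 at −78 °C before an anionic Fries shift can set in.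

Step 5
Reactants: 3 1,3-bis(methoxymethoxy)-5-(triisopropylsilyloxy)benzene; 7 2-iodo-3,5-dimethoxyphenyl N,N-diethylcarbamate
Product: 10 biaryl carbamate (2-[2,6-bis(methoxymethoxy)-4-(triisopropylsilyloxy)phenyl]-3,5-dimethoxyphenyl N,N-diethylcarbamate), via aryllithium 8 (not isolated), via arylzinc chloride 9 (not isolated)
Conditions: 3, n-BuLi, THF, 0 °C; ZnCl2, 0 °C → rt; then 7, Pd2(dba)3 (2.5 mol %), RuPhos (2-dicyclohexylphosphino-2′,6′-diisopropoxybiphenyl, 10 mol %), THF, 70 °C
Reagents that add atoms: none
Why: Directed ortho metalation between the two methoxymethoxy groups, lithium-to-zinc exchange and Negishi coupling under a bulky dialkylbiarylphosphine palladium catalyst is an established way to tetra-ortho-substituted biaryls and sidesteps the protodeboronation typical of 2,6-dioxygenated arylboron reagents.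

Step 6
Reactants: 10 biaryl carbamate
Product: 12 iodinated biaryl carbamate (2-[2,6-bis(methoxymethoxy)-4-(triisopropylsilyloxy)phenyl]-6-iodo-3,5-dimethoxyphenyl N,N-diethylcarbamate), via lithiated biaryl carbamate 11 (not isolated)
Conditions: s-BuLi, TMEDA, THF, −78 °C; then I2, −78 °C → rt
Reagents that add atoms: iodine, II
Why: Directed ortho metalation again: the single free position ortho to the carbamate, also flanked by the C5 methoxy, should be lithiated faster than the sites next to the weaker acetal directors on the other ring, and iodine then fixes the halogen at the future C4a.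

Step 7
Reactants: 12 iodinated biaryl carbamate
Product: 13 biaryl ortho-iodophenol (2-[2,6-bis(methoxymethoxy)-4-(triisopropylsilyloxy)phenyl]-6-iodo-3,5-dimethoxyphenol)
Conditions: Cp2Zr(H)Cl (3 equiv), THF, rt; aq. NaHCO3
Reagents that add atoms: none
Why: Reductive cleavage of the aryl O-carbamate by hydrozirconation of its carbonyl group and collapse to the zirconium phenoxide is a known mild deprotection that should leave the aryl iodide, the silyl ether and the acetals untouched.

Step 8
Reactants: 13 biaryl ortho-iodophenol; 14 4-ethynylanisole; 15 carbon monoxide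
Product: 18 unit 2 flavone (8-[2,6-bis(methoxymethoxy)-4-(triisopropylsilyloxy)phenyl]-5,7-dimethoxy-2-(4-methoxyphenyl)chromen-4-one), via ynone 16 (not isolated), via enaminone 17 (not isolated)
Conditions: PdCl2(PPh3)2 (5 mol %), CO (20 atm), Et2NH, DMF, 100–120 °C
Reagents that add atoms: none
Why: Oxidative addition of the C4a–I bond of 13 to zerovalent palladium (formed in situ from PdCl2(PPh3)2), migratory insertion of carbon monoxide and transfer of the amine-deprotonated alkyne 14 to the resulting aroyl complex of divalent palladium, followed by reductive elimination, should forge C4a–C4 and C4–C3 and release ynone 16. Diethylamine then adds to the triple bond to give enaminone 17, and the C8a oxygen attacks the amine-bearing carbon and expels the amine, forming O1–C2. The closest known reaction type is the carbonylative Sonogashira annulation of ortho-iodophenols with terminal alkynes to flavones under a palladium phosphine catalyst, a secondary amine and carbon monoxide. The single ring formed, ring C of unit 2, closes in the 6-endo mode by addition–elimination at C2. No stereocentre arises, and the biaryl axis is not a stereogenic element at this stage because ring A of unit 1 is still symmetric. The step needs acylation at C4a only, which the iodine placed there by directed metalation guarantees; flavone instead of aurone closure, which the amine adduct secures by removing the 5-exo path; and carbonylation in preference to direct alkynylation or amide formation, which carbon monoxide pressure, the absence of copper and the two ortho substituents shielding the aroyl palladium from the bulky amine should favour.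

Step 9
Reactants: 18 unit 2 flavone
Product: 19 flavone phenol (8-[4-hydroxy-2,6-bis(methoxymethoxy)phenyl]-5,7-dimethoxy-2-(4-methoxyphenyl)chromen-4-one)
Conditions: TBAF, THF, 0 °C; aq. NH4Cl
Reagents that add atoms: none
Why: Fluoride-induced desilylation of the aryl silyl ether should expose only the oxygen para to the biaryl bond, since the flavone, the methyl ethers and the acetals are inert to TBAF.

Step 10
Reactants: 19 flavone phenol
Product: 20 flavone ortho-iodophenol (8-[4-hydroxy-3-iodo-2,6-bis(methoxymethoxy)phenyl]-5,7-dimethoxy-2-(4-methoxyphenyl)chromen-4-one)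
Conditions: I2 (1.0 equiv), NaHCO3, THF/H2O, 0 °C
Reagents that add atoms: iodine, II
Why: Electrophilic aromatic iodination through the phenoxide should occur once at one of the two equivalent positions ortho to the free hydroxyl, which are far more nucleophilic than the neutral, carbonyl-deactivated ring A of unit 2.

Step 11
Reactants: 20 flavone ortho-iodophenol; 14 4-ethynylanisole; 15 carbon monoxide
Product: 23 protected biflavone (6-[5,7-dimethoxy-2-(4-methoxyphenyl)-4-oxochromen-8-yl]-5,7-bis(methoxymethoxy)-2-(4-methoxyphenyl)chromen-4-one), via ynone 21 (not isolated), via enaminone 22 (not isolated)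
Conditions: PdCl2(PPh3)2 (5 mol %), CO (20 atm), Et2NH, DMF, 100–120 °C
Reagents that add atoms: none
Why: The carbonylative Sonogashira annulation of step 8 is repeated at an unhindered phenol, and because the C8a oxygen of unit 1 is the only free hydroxyl next to the iodine the pyranone can only close in the sense that places the biaryl bond at C6.

Step 12
Reactants: 23 protected biflavone
Product: 24 target (5,7-dihydroxy-6-[5-hydroxy-7-methoxy-2-(4-methoxyphenyl)-4-oxochromen-8-yl]-2-(4-methoxyphenyl)chromen-4-one)
Conditions: BCl3 (excess), CH2Cl2, −78 °C → rt; MeOH quench, aqueous work-up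
Reagents that add atoms: none
Why: Lewis-acid ether cleavage: BCl3 should remove both acetals and, through its chelate with the C4 carbonyl of unit 2, the peri 5-O-methyl group, whereas the non-chelated 7- and 4′-methyl ethers are known to resist this reagent at or below room temperature.

Compound list
1 | phloroglucinol (benzene-1,3,5-triol) | Oc1cc(O)cc(O)c1 | starting material
2 | 3,5-bis(methoxymethoxy)phenol | COCOc1cc(O)cc(OCOC)c1 | intermediate
3 | 1,3-bis(methoxymethoxy)-5-(triisopropylsilyloxy)benzene | COCOc1cc(OCOC)cc(O[Si](C(C)C)(C(C)C)C(C)C)c1 | intermediate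
4 | 3,5-dimethoxyphenol | COc1cc(O)cc(OC)c1 | starting material
5 | 3,5-dimethoxyphenyl N,N-diethylcarbamate | CCN(CC)C(=O)Oc1cc(OC)cc(OC)c1 | intermediate
6 | [2-(diethylcarbamoyloxy)-4,6-dimethoxyphenyl]lithium (formed in the flask, not isolated) | CCN(CC)C(=O)Oc1cc(OC)cc(OC)c1[Li] | intermediate
7 | 2-iodo-3,5-dimethoxyphenyl N,N-diethylcarbamate | CCN(CC)C(=O)Oc1cc(OC)cc(OC)c1I | intermediate
8 | [2,6-bis(methoxymethoxy)-4-(triisopropylsilyloxy)phenyl]lithium (formed in the flask, not isolated) | COCOc1cc(O[Si](C(C)C)(C(C)C)C(C)C)cc(OCOC)c1[Li] | intermediate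
9 | [2,6-bis(methoxymethoxy)-4-(triisopropylsilyloxy)phenyl]zinc chloride (formed in the flask, not isolated) | COCOc1cc(O[Si](C(C)C)(C(C)C)C(C)C)cc(OCOC)c1[Zn]Cl | intermediate
10 | 2-[2,6-bis(methoxymethoxy)-4-(triisopropylsilyloxy)phenyl]-3,5-dimethoxyphenyl N,N-diethylcarbamate | CCN(CC)C(=O)Oc1cc(OC)cc(OC)c1-c1c(OCOC)cc(O[Si](C(C)C)(C(C)C)C(C)C)cc1OCOC | intermediate
11 | {3-[2,6-bis(methoxymethoxy)-4-(triisopropylsilyloxy)phenyl]-2-(diethylcarbamoyloxy)-4,6-dimethoxyphenyl}lithium (formed in the flask, not isolated) | CCN(CC)C(=O)Oc1c([Li])c(OC)cc(OC)c1-c1c(OCOC)cc(O[Si](C(C)C)(C(C)C)C(C)C)cc1OCOC | intermediate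
12 | 2-[2,6-bis(methoxymethoxy)-4-(triisopropylsilyloxy)phenyl]-6-iodo-3,5-dimethoxyphenyl N,N-diethylcarbamate | CCN(CC)C(=O)Oc1c(I)c(OC)cc(OC)c1-c1c(OCOC)cc(O[Si](C(C)C)(C(C)C)C(C)C)cc1OCOC | intermediate
13 | 2-[2,6-bis(methoxymethoxy)-4-(triisopropylsilyloxy)phenyl]-6-iodo-3,5-dimethoxyphenol | COCOc1cc(O[Si](C(C)C)(C(C)C)C(C)C)cc(OCOC)c1-c1c(O)c(I)c(OC)cc1OC | intermediate
14 | 4-ethynylanisole (1-ethynyl-4-methoxybenzene) | COc1ccc(C#C)cc1 | starting material
15 | carbon monoxide | [C-]#[O+] | starting material
16 | 1-{3-[2,6-bis(methoxymethoxy)-4-(triisopropylsilyloxy)phenyl]-2-hydroxy-4,6-dimethoxyphenyl}-3-(4-methoxyphenyl)prop-2-yn-1-one (formed in the flask, not isolated) | COc1ccc(C#CC(=O)c2c(O)c(-c3c(OCOC)cc(O[Si](C(C)C)(C(C)C)C(C)C)cc3OCOC)c(OC)cc2OC)cc1 | intermediate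
17 | (E)-1-{3-[2,6-bis(methoxymethoxy)-4-(triisopropylsilyloxy)phenyl]-2-hydroxy-4,6-dimethoxyphenyl}-3-(diethylamino)-3-(4-methoxyphenyl)prop-2-en-1-one (formed in the flask, not isolated; either alkene geometry converges) | CCN(CC)/C(=C/C(=O)c1c(O)c(-c2c(OCOC)cc(O[Si](C(C)C)(C(C)C)C(C)C)cc2OCOC)c(OC)cc1OC)c1ccc(OC)cc1 | intermediate
18 | 8-[2,6-bis(methoxymethoxy)-4-(triisopropylsilyloxy)phenyl]-5,7-dimethoxy-2-(4-methoxyphenyl)chromen-4-one | COc1ccc(-c2cc(=O)c3c(OC)cc(OC)c(-c4c(OCOC)cc(O[Si](C(C)C)(C(C)C)C(C)C)cc4OCOC)c3o2)cc1 | intermediate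
19 | 8-[4-hydroxy-2,6-bis(methoxymethoxy)phenyl]-5,7-dimethoxy-2-(4-methoxyphenyl)chromen-4-one | COc1ccc(-c2cc(=O)c3c(OC)cc(OC)c(-c4c(OCOC)cc(O)cc4OCOC)c3o2)cc1 | intermediate
20 | 8-[4-hydroxy-3-iodo-2,6-bis(methoxymethoxy)phenyl]-5,7-dimethoxy-2-(4-methoxyphenyl)chromen-4-one (racemic about the biaryl axis) | COc1ccc(-c2cc(=O)c3c(OC)cc(OC)c(-c4c(OCOC)cc(O)c(I)c4OCOC)c3o2)cc1 | intermediate
21 | 8-{4-hydroxy-2,6-bis(methoxymethoxy)-3-[3-(4-methoxyphenyl)prop-2-ynoyl]phenyl}-5,7-dimethoxy-2-(4-methoxyphenyl)chromen-4-one (formed in the flask, not isolated) | COc1ccc(C#CC(=O)c2c(O)cc(OCOC)c(-c3c(OC)cc(OC)c4c(=O)cc(-c5ccc(OC)cc5)oc34)c2OCOC)cc1 | intermediate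
22 | 8-{3-[(E)-3-(diethylamino)-3-(4-methoxyphenyl)prop-2-enoyl]-4-hydroxy-2,6-bis(methoxymethoxy)phenyl}-5,7-dimethoxy-2-(4-methoxyphenyl)chromen-4-one (formed in the flask, not isolated; either alkene geometry converges) | CCN(CC)/C(=C/C(=O)c1c(O)cc(OCOC)c(-c2c(OC)cc(OC)c3c(=O)cc(-c4ccc(OC)cc4)oc23)c1OCOC)c1ccc(OC)cc1 | intermediate
23 | 6-[5,7-dimethoxy-2-(4-methoxyphenyl)-4-oxochromen-8-yl]-5,7-bis(methoxymethoxy)-2-(4-methoxyphenyl)chromen-4-one (racemic about the biaryl axis) | COc1ccc(-c2cc(=O)c3c(OCOC)c(-c4c(OC)cc(OC)c5c(=O)cc(-c6ccc(OC)cc6)oc45)c(OCOC)cc3o2)cc1 | intermediate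
24 | 5,7-dihydroxy-6-[5-hydroxy-7-methoxy-2-(4-methoxyphenyl)-4-oxochromen-8-yl]-2-(4-methoxyphenyl)chromen-4-one (no axial configuration defined) | COc1ccc(-c2cc(=O)c3c(O)c(-c4c(OC)cc(O)c5c(=O)cc(-c6ccc(OC)cc6)oc45)c(O)cc3o2)cc1 | target

Total step count: 12.
Longest linear sequence: 10 steps (steps 3–12 from 3,5-dimethoxyphenol; steps 1, 2 and 5–12 from phloroglucinol are equally long).

Steps most likely to fail

1. Step 8 (key step). Oxidative addition and acetylide transfer at the electron-rich, doubly ortho-substituted C4a may be slow. Aminocarbonylation by diethylamine, carbonyl-free alkynylation followed by furan closure, or reductive loss of iodine could then outrun ynone formation. Fallback, setting out from 13 and returning at 16 (and through 17 at 18): the C4 carbon is brought in as a formyl group instead of carbon monoxide. Deprotonation of 13 with NaH, iodine–lithium exchange with t-BuLi in THF at −78 °C and a DMF quench should give 3-[2,6-bis(methoxymethoxy)-4-(triisopropylsilyloxy)phenyl]-2-hydroxy-4,6-dimethoxybenzaldehyde F1. Addition of the lithium acetylide of 14 (n-BuLi, THF, −78 → 0 °C, excess to absorb the phenol proton) should give racemic 1-{3-[2,6-bis(methoxymethoxy)-4-(triisopropylsilyloxy)phenyl]-2-hydroxy-4,6-dimethoxyphenyl}-3-(4-methoxyphenyl)prop-2-yn-1-ol F2. Oxidation with MnO2 in CH2Cl2 gives ynone 16, which diethylamine in ethanol closes through 17 to 18 by the same addition–elimination.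

2. Step 5. Reductive elimination from the tetra-ortho-substituted diaryl palladium intermediate may be slow, letting protonation or homocoupling of the arylzinc and reduction of the iodide take over. Fallback, setting out from 5 and 3 and returning at 10: a Suzuki–Miyaura coupling with the roles of the two rings reversed. Aryllithium 6 (from 5 as in step 4) is trapped with 2-isopropoxy-4,4,5,5-tetramethyl-1,3,2-dioxaborolane to give 3,5-dimethoxy-2-(4,4,5,5-tetramethyl-1,3,2-dioxaborolan-2-yl)phenyl N,N-diethylcarbamate F3. Aryllithium 8 (from 3 as in step 5) is trapped with iodine to give 2-iodo-1,3-bis(methoxymethoxy)-5-(triisopropylsilyloxy)benzene F4. Coupling of F3 and F4 with Pd(OAc)2, SPhos (2-dicyclohexylphosphino-2′,6′-dimethoxybiphenyl) and K3PO4 in toluene with a little water at 100 °C should give 10.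

3. Step 11. On the advanced iodophenol, amide formation at the aroyl palladium stage, deiodination, or attack of the amine on the pyranone already present may compete at the temperature required. Fallback, setting out from 19 (so that the iodination of step 10 is also bypassed) and returning at 21 (and through 22 at 23): magnesium-mediated ortho-formylation of the phenol (MgCl2, Et3N, paraformaldehyde, MeCN, reflux) should give 3-[5,7-dimethoxy-2-(4-methoxyphenyl)-4-oxochromen-8-yl]-6-hydroxy-2,4-bis(methoxymethoxy)benzaldehyde F5. Addition of (4-methoxyphenyl)ethynylmagnesium bromide (from 14 and EtMgBr, THF, −40 °C, aldehyde-selective over the flavone carbonyl) should give 8-{4-hydroxy-3-[1-hydroxy-3-(4-methoxyphenyl)prop-2-yn-1-yl]-2,6-bis(methoxymethoxy)phenyl}-5,7-dimethoxy-2-(4-methoxyphenyl)chromen-4-one F6 as a mixture of diastereomers (carbinol centre and axis) that converges on oxidation. MnO2 in CH2Cl2 gives ynone 21, which diethylamine in ethanol closes through 22 to 23.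

Further compounds
F1 | step 8 | 3-[2,6-bis(methoxymethoxy)-4-(triisopropylsilyloxy)phenyl]-2-hydroxy-4,6-dimethoxybenzaldehyde | COCOc1cc(O[Si](C(C)C)(C(C)C)C(C)C)cc(OCOC)c1-c1c(O)c(C=O)c(OC)cc1OC
F2 | step 8 | 1-{3-[2,6-bis(methoxymethoxy)-4-(triisopropylsilyloxy)phenyl]-2-hydroxy-4,6-dimethoxyphenyl}-3-(4-methoxyphenyl)prop-2-yn-1-ol (racemic) | COc1ccc(C#CC(O)c2c(O)c(-c3c(OCOC)cc(O[Si](C(C)C)(C(C)C)C(C)C)cc3OCOC)c(OC)cc2OC)cc1
F3 | step 5 | 3,5-dimethoxy-2-(4,4,5,5-tetramethyl-1,3,2-dioxaborolan-2-yl)phenyl N,N-diethylcarbamate | CCN(CC)C(=O)Oc1cc(OC)cc(OC)c1B1OC(C)(C)C(C)(C)O1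
F4 | step 5 | 2-iodo-1,3-bis(methoxymethoxy)-5-(triisopropylsilyloxy)benzene | COCOc1cc(O[Si](C(C)C)(C(C)C)C(C)C)cc(OCOC)c1I
F5 | step 11 | 3-[5,7-dimethoxy-2-(4-methoxyphenyl)-4-oxochromen-8-yl]-6-hydroxy-2,4-bis(methoxymethoxy)benzaldehyde (racemic about the biaryl axis) | COc1ccc(-c2cc(=O)c3c(OC)cc(OC)c(-c4c(OCOC)cc(O)c(C=O)c4OCOC)c3o2)cc1
F6 | step 11 | 8-{4-hydroxy-3-[1-hydroxy-3-(4-methoxyphenyl)prop-2-yn-1-yl]-2,6-bis(methoxymethoxy)phenyl}-5,7-dimethoxy-2-(4-methoxyphenyl)chromen-4-one (mixture of diastereomers, racemic) | COc1ccc(C#CC(O)c2c(O)cc(OCOC)c(-c3c(OC)cc(OC)c4c(=O)cc(-c5ccc(OC)cc5)oc34)c2OCOC)cc1
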